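54.3 min⁻¹ is what the ash run gives for the turnover frequency, the target made per catalyst charged per minute, averaged up to its last reading.

in all of them: substrate 0.030 M; added ligand 0.12 mM

| flask | reagent | free catalyst | temperature | remark | time |
|---|---|---|---|---|---|
| larch | 0.027 M | 15 µM | 10 °C | run made earlier |  |
| ash | 0.027 M | 29 µM | 25 °C | run made earlier |  |
| birch | 0.027 M | 52 µM | 10 °C | run made earlier |  |
| Thursday's | 0.0270 M | 60 µM | 25 °C |  | 2.5 min |
| Tuesday's | 0.0270 M | 15 µM | 25 °C |  | 4.0 min |

larch run (percent of the substrate charged)

| time / min | target / % | substrate / % |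
|---|---|---|
| 0.333 | 0 | 101.2 |
| 0.667 | 0.6 | 100.6 |
| 1.33 | 2.3 | 97.8 |
| 2.00 | 1.9 | 99.0 |
| 3.00 | 3.7 | 96.0 |

ash run (percent of the substrate charged)

| time / s | target / % | substrate / % |
|---|---|---|
| 15.0 | 1.9 | 97.8 |
| 30.0 | 4.0 | 97.3 |
| 50.0 | 5.7 | 97.0 |
| 60.0 | 6.8 | 94.7 |
| 80.0 | 7.0 | 94.0 |

birch run (percent of the substrate charged)

| time / min | target / % | substrate / % |
|---|---|---|
| 0.500 | 0.7 | 99.6 |
| 1.00 | 0.5 | 96.2 |
| 2.00 | 7.3 | 94.5 |
| 3.00 | 9.2 | 88.4 |

(standard deviation of a reading: 1 percentage point)

* the winner by amount of target, in percent of the substrate charged; "neither" if no more than 2 percentage points parts them (Thursday's / Tuesday's / neither)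
* how much target is there at the end, in percent of the substrate charged: Thursday's
* how much target is there at the end, in percent of the substrate charged: Tuesday's

- the numbers in the tables scatter by 1 percentage point (one standard deviation)
- on the list of suspects stand: substrate + free catalyst <-> catalyst intermediate A; reagent + catalyst intermediate A <-> catalyst intermediate B; catalyst intermediate B <-> released group + catalyst intermediate C; catalyst intermediate C -> free catalyst + target; free catalyst + added ligand <-> idle complex

Both new flasks stand at 25 °C, the temperature of ash, so this count carries over, although the last ash reading, 7.0%, has a scatter of 1 percentage point. At 10 °C the same count gives 24.7 min⁻¹ in larch and 17.7 min⁻¹ in birch, which holds 3.47 times the catalyst of larch. The last larch reading is 3.7% with that same scatter, so the reckoning here takes the rate as proportional to the catalyst charged.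

On this count Thursday's curve starts with a slope of 0.109 min⁻¹ as a fraction of the substrate charge. The reagent is the limiting reagent, charged at 90.0% of the substrate, and that is the level the target can run into. The straight line would reach this level at 8.29 min, later than the asked 2.5 min, so that corner of the line falls outside Thursday's run. The line itself ends at 27.2%. Taking the slope as proportional to the reagent left, read at mid-time, keeps 84.9% of it, which gives 23.1%. Tuesday's line ends at 10.9%, the same correction keeps 94.0%, and the reckoning gives 10.2%. On this reckoning Thursday's leads by 13 points, more than the margin of 2 points.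

The forecast names Thursday's, with 26% for Thursday's, higher than the reckoning here, and 12% for Tuesday's, on the grounds that the rate is “about first order in catalyst”.

Thursday's gives 21.7% and Tuesday's 10.0%, so Thursday's wins.

    substrate + free catalyst ⇌ catalyst intermediate A (K = 12.0 L mol⁻¹, k = 1100 L mol⁻¹ s⁻¹, Ea = 42.0 kJ mol⁻¹, ΔH = −5.00 kJ mol⁻¹)
    reagent + catalyst intermediate A ⇌ catalyst intermediate B (K = 35.0 L mol⁻¹, k = 1000 L mol⁻¹ s⁻¹, Ea = 45.0 kJ mol⁻¹, ΔH = −25.0 kJ mol⁻¹)
    catalyst intermediate B ⇌ released group + catalyst intermediate C (K = 0.00470 M, k = 9.50 s⁻¹, Ea = 69.0 kJ mol⁻¹, ΔH = −8.00 kJ mol⁻¹)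
    catalyst intermediate C → free catalyst + target (k = 41.0 s⁻¹, Ea = 64.0 kJ mol⁻¹)
    free catalyst + added ligand ⇌ idle complex, settled at all times (K = 6200 L mol⁻¹, ΔH = −35.0 kJ mol⁻¹)
    (constants at 25 °C)

At 2.50 min Thursday's still holds 75.9% of its reagent. Counted back per catalyst charged, Thursday's averaged 43.4 min⁻¹ and Tuesday's 50.2 min⁻¹. In a neighbour of Thursday's charged with 2.4 × 10⁻⁴ M of free catalyst, the straight line at 54.3 min⁻¹ reaches the reagent level at 2.07 min, before 2.5 min, and at 2.50 min that flask stands at 52.2% target with 42% of its reagent left.

(Readings and results stem from a simulated flask on assumed constants; the scatter is artificial.)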